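Ring A is disconnected last. Its C4a–C5 bond comes from a thermal cyclobutenone ring expansion and its C8–C8a bond from addition of a C6-metalated 2-aryl-3-methoxy-4-pyranone (rings B and C) to methyl semisquarate. The key step exploits the A-ring array C5-OH, C6-H, C7-OMe, C8-OMe beside the ring oxygen on C8a: on heating, the 3,4-dimethoxy-4-(pyranon-6-yl)cyclobutenone opens to a dienylketene whose ketene carbon closes onto pyranone C5, so the ketene oxygen becomes the lone chelated C5 hydroxyl and the two methoxy-bearing cyclobutene carbons become C7 and C8. The flavone is thus formed in one operation, with no phenol protection or selective demethylation.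

Key step: step 11

Assumption: methyl semisquarate is taken to behave like its isopropyl and tert-butyl analogues in preparation and in regioselective carbonyl addition; all sp3 stereocenters of the intermediates are racemic or mixed and vanish before the achiral target.

Step 1
Reactants: 1 2-bromoanisole; 2 furfural
Product: 4 racemic (furan-2-yl)(2-methoxyphenyl)methanol, via 2-methoxyphenylmagnesium bromide 3 (not isolated)
Conditions: Mg, I2 (cat.), THF, 23 → 40 °C; then 2, 0 °C; sat. aq NH4Cl
Reagents that add atoms: none
Why: Grignard addition of the arylmagnesium bromide to the unhindered aldehyde should be fast and clean; the carbinol stereocenter forms without control (racemic), which is harmless because it is erased in step 5.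

Step 2
Reactants: 4 racemic (furan-2-yl)(2-methoxyphenyl)methanol
Product: 5 6-hydroxy-2-(2-methoxyphenyl)-2H-pyran-3(6H)-one (racemic, anomer mixture)
Conditions: NBS, NaHCO3, THF/H2O (4:1), 0 °C
Reagents that add atoms: water (O)
Why: Achmatowicz rearrangement, in which the furan is oxidized in preference to the less electron-rich anisole ring, water opens the ring to the cis-enedione and the carbinol oxygen recloses it to the pyranone hemiacetal; the anomeric center forms as a mixture and is erased later together with C2.

Step 3
Reactants: 5 6-hydroxy-2-(2-methoxyphenyl)-2H-pyran-3(6H)-one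
Product: 6 6-methoxy-2-(2-methoxyphenyl)-2H-pyran-3(6H)-one (racemic, cis/trans mixture)
Conditions: HC(OMe)3, BF3·OEt2 (cat.), CH2Cl2, 0 °C
Reagents that add atoms: trimethyl orthoformate (COC(OC)OC)
Why: Acid-catalysed glycosidation through the ring oxocarbenium ion, with the orthoester as methanol source and water scavenger, caps the hemiacetal that would ring-open under the basic conditions of step 4; the anomeric ratio is of no consequence.

Step 4
Reactants: 6 6-methoxy-2-(2-methoxyphenyl)-2H-pyran-3(6H)-one
Product: 7 4,5-epoxy-6-methoxy-2-(2-methoxyphenyl)tetrahydro-2H-pyran-3-one (racemic, diastereomer mixture)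
Conditions: 30% H2O2, NaHCO3, MeOH/H2O, 0 °C
Reagents that add atoms: hydrogen peroxide (OO)
Why: Weitz–Scheffer nucleophilic epoxidation, in which hydroperoxide adds to the enone β-carbon C5 and the enolate closes the oxirane (mainly anti to the C6 methoxy group expected), brings in the C4 oxygen with an oxidant to which the anisole ring is inert; the diastereomer mixture is carried on because every sp3 center disappears in step 5.

Step 5
Reactants: 7 4,5-epoxy-6-methoxy-2-(2-methoxyphenyl)tetrahydro-2H-pyran-3-one
Product: 8 3-hydroxy-2-(2-methoxyphenyl)-4H-pyran-4-one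
Conditions: 2 M aq H2SO4, dioxane, 90 °C
Reagents that add atoms: none
Why: Acid-promoted isomerization of the α,β-epoxy ketone to the enolized 1,2-dione, β-elimination of methanol from the acetal and enolization toward the aryl-bearing carbon should give the 3-hydroxy-4-pyranone, the same sequence that converts the 2-methyl epoxy ketone into maltol; no stereocenter remains.

Step 6
Reactants: 8 3-hydroxy-2-(2-methoxyphenyl)-4H-pyran-4-one
Product: 9 3-methoxy-2-(2-methoxyphenyl)-4H-pyran-4-one
Conditions: MeI, K2CO3, acetone, 56 °C
Reagents that add atoms: iodomethane (CI)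
Why: Williamson O-methylation of the acidic enolic hydroxyl with a carbonate base is standard for 3-hydroxy-4-pyranones, and the pyranone carbonyl is not alkylated by MeI under these conditions.

Step 7
Reactants: 10 dimethyl squarate (3,4-dimethoxycyclobut-3-ene-1,2-dione)
Product: 11 racemic 4-hydroxy-2,3-dimethoxycyclobut-2-en-1-one
Conditions: LiAlH(OtBu)3 (1.0 equiv), THF, −78 → −20 °C; then cold 1 M HCl
Reagents that add atoms: none
Why: Chemoselective 1,2-reduction of one of the two equivalent vinylogous-ester carbonyls by the bulky, mild alkoxyaluminium hydride at low temperature should stop at the monoalcohol, which forms racemic.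

Step 8
Reactants: 11 racemic 4-hydroxy-2,3-dimethoxycyclobut-2-en-1-one
Product: 12 3-methoxycyclobut-3-ene-1,2-dione (methyl semisquarate)
Conditions: 12 M HCl (cat.), CH2Cl2, 23 °C; used at once
Reagents that add atoms: none
Why: Acid-catalysed 1,3-carbonyl transposition (protonation of the enol ether, tautomerization, β-elimination of methanol) should give the semisquarate, as it does for the higher alkyl esters; the stereocenter is lost.

Step 9
Reactants: 9 3-methoxy-2-(2-methoxyphenyl)-4H-pyran-4-one; 12 3-methoxycyclobut-3-ene-1,2-dione
Product: 14 racemic 4-hydroxy-3-methoxy-4-[5-methoxy-6-(2-methoxyphenyl)-4-oxo-4H-pyran-2-yl]cyclobut-2-en-1-one, via 6-lithio pyranone 13 (not isolated)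
Conditions: lithium 2,2,6,6-tetramethylpiperidide (1.0 equiv), THF, −78 °C, 15 min; then cannulated into 12, THF, −78 °C; sat. aq NH4Cl
Reagents that add atoms: none
Why: α-Lithiation at C6–H next to the ring oxygen, the same site as the C2-lithiation of chromones by hindered lithium amides, followed by 1,2-addition to the ketone-like carbonyl of 12 that flanks the methoxy-bearing carbon (the other carbonyl is a deactivated vinylogous ester), should form the future C8–C8a bond; the quaternary carbinol center forms racemic.

Step 10
Reactants: 14 racemic 4-hydroxy-3-methoxy-4-[5-methoxy-6-(2-methoxyphenyl)-4-oxo-4H-pyran-2-yl]cyclobut-2-en-1-one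
Product: 15 racemic 3,4-dimethoxy-4-[5-methoxy-6-(2-methoxyphenyl)-4-oxo-4H-pyran-2-yl]cyclobut-2-en-1-one
Conditions: MeI (excess), Ag2O, MeCN, 23 °C, dark
Reagents that add atoms: iodomethane (CI)
Why: Purdie-type methylation with MeI and Ag2O etherifies the tertiary alcohol without generating a free alkoxide, which would trigger ring opening of the 4-hydroxycyclobutenone; the stereocenter is untouched.

Step 11
Reactants: 15 racemic 3,4-dimethoxy-4-[5-methoxy-6-(2-methoxyphenyl)-4-oxo-4H-pyran-2-yl]cyclobut-2-en-1-one
Product: 18 5-hydroxy-3,7,8,2'-tetramethoxyflavone, via dienylketene 16 (not isolated), via 4a-H cyclohexadienone 17 (not isolated)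
Conditions: toluene (0.02 M, degassed), 110 °C, argon
Reagents that add atoms: none
Why: Heating should cause thermal conrotatory four-electron opening of the cyclobutenone C1–C4 bond, in which the donor methoxy group on the quaternary carbon rotates outward and so turns the pyranonyl group inward, giving (Z)-dienylketene 16. The ketene carbon then bonds to pyranone C5 in a thermal disrotatory six-electron electrocyclization that makes the C4a–C5 bond and closes ring A as a six-membered carbocycle fused to ring C (17). Enolization of the doubly activated C4a–H of 17 gives the phenol, driven by aromatization and by the hydrogen bond from the new C5 hydroxyl to the C4 carbonyl. This is the Moore ring expansion of 4-alkenyl- and 4-aryl-4-alkoxycyclobutenones to hydroquinone monoethers, applied here with the C5=C6 double bond of a 4-pyranone as the unsaturated arm. No stereocenter is created in the product, and the stereocenter of 15 and the transient one of 17 are erased. The step needs inward rotation of the pyranonyl arm, which the outward preference of the methoxy group secures, and closure at one site only, which is secured because C5 is the sole free carbon next to C6; the 5-OH, 6-H, 7-OMe, 8-OMe pattern then follows from connectivity alone.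

Compound list
1 | 2-bromoanisole | COc1ccccc1Br | starting material
2 | furfural | O=Cc1ccco1 | starting material
3 | 2-methoxyphenylmagnesium bromide | COc1ccccc1[Mg]Br | intermediate
4 | (furan-2-yl)(2-methoxyphenyl)methanol, racemic | COc1ccccc1C(O)c1ccco1 | intermediate
5 | 6-hydroxy-2-(2-methoxyphenyl)-2H-pyran-3(6H)-one, racemic anomer mixture | COc1ccccc1C1OC(O)C=CC1=O | intermediate
6 | 6-methoxy-2-(2-methoxyphenyl)-2H-pyran-3(6H)-one, racemic cis/trans mixture | COc1ccccc1C1OC(OC)C=CC1=O | intermediate
7 | 4,5-epoxy-6-methoxy-2-(2-methoxyphenyl)tetrahydro-2H-pyran-3-one, racemic diastereomer mixture | COc1ccccc1C1OC(OC)C2OC2C1=O | intermediate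
8 | 3-hydroxy-2-(2-methoxyphenyl)-4H-pyran-4-one | COc1ccccc1-c1occc(=O)c1O | intermediate
9 | 3-methoxy-2-(2-methoxyphenyl)-4H-pyran-4-one | COc1ccccc1-c1occc(=O)c1OC | intermediate
10 | dimethyl squarate | COC1=C(OC)C(=O)C1=O | starting material
11 | 4-hydroxy-2,3-dimethoxycyclobut-2-en-1-one, racemic | COC1=C(OC)C(O)C1=O | intermediate
12 | 3-methoxycyclobut-3-ene-1,2-dione | COC1=CC(=O)C1=O | intermediate
13 | 6-lithio-3-methoxy-2-(2-methoxyphenyl)-4H-pyran-4-one | [Li]c1cc(=O)c(OC)c(-c2ccccc2OC)o1 | intermediate
14 | 4-hydroxy-3-methoxy-4-[5-methoxy-6-(2-methoxyphenyl)-4-oxo-4H-pyran-2-yl]cyclobut-2-en-1-one, racemic | O=C1C=C(OC)C1(O)c1cc(=O)c(OC)c(-c2ccccc2OC)o1 | intermediate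
15 | 3,4-dimethoxy-4-[5-methoxy-6-(2-methoxyphenyl)-4-oxo-4H-pyran-2-yl]cyclobut-2-en-1-one, racemic | O=C1C=C(OC)C1(OC)c1cc(=O)c(OC)c(-c2ccccc2OC)o1 | intermediate
16 | (Z)-3,4-dimethoxy-4-[5-methoxy-6-(2-methoxyphenyl)-4-oxo-4H-pyran-2-yl]buta-1,3-dien-1-one (dienylketene) | O=C=C/C(OC)=C(/OC)c1cc(=O)c(OC)c(-c2ccccc2OC)o1 | intermediate
17 | 3,7,8-trimethoxy-2-(2-methoxyphenyl)-4aH-chromene-4,5-dione, racemic | COc1ccccc1C1=C(OC)C(=O)C2C(=O)C=C(OC)C(OC)=C2O1 | intermediate
18 | 5-hydroxy-3,7,8,2'-tetramethoxyflavone | COc1ccccc1-c1oc2c(OC)c(OC)cc(O)c2c(=O)c1OC | target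

Total step count: 11 (steps 1–6 for the pyranone, steps 7–8 for the four-carbon unit, steps 9–11 for union and ring A).
Longest linear sequence: 9 steps (1, 2, 3, 4, 5, 6, 9, 10, 11).

Steps most likely to fail

Step 9. The C6-lithiated pyranone may add in a conjugate sense to pyranone that is not yet metalated, or fragment before it is trapped. Deprotonation may also compete at C5 or on the anisole ring, and the carbanion may attack the enol-ether carbon of 12 with loss of methoxide instead of the carbonyl. The fallback sets out from 9 and returns at 14. C6–H is zincated with TMPZnCl·LiCl (THF, 25 °C, no added Lewis acid), the conditions under which chromones are metalated next to the ring oxygen, to give 6-(chlorozincio)-3-methoxy-2-(2-methoxyphenyl)-4H-pyran-4-one F1, which does not add to the pyranone. Iodolysis with I2 should give 6-iodo-3-methoxy-2-(2-methoxyphenyl)-4H-pyran-4-one F2, which is isolated. Iodine–magnesium exchange with iPrMgCl·LiCl (THF, −78 °C) then generates [5-methoxy-6-(2-methoxyphenyl)-4-oxo-4H-pyran-2-yl]magnesium chloride F3 with no amide base and no unmetalated pyranone present. Addition of F3 to 12 at −78 °C and an NH4Cl quench should give 14.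

Step 11. The dienylketene may dimerize or be captured by adventitious nucleophiles before the six-electron closure onto the electron-poor C5=C6 bond, or the tertiary methyl ether may ionize on heating, so that ring A is not formed. The fallback sets out from Grignard reagent 3 and returns at 18 by classical flavone chemistry, at the price of the regiochemical and demethylation questions the main route avoids. Carboxylation of 3 with CO2 and acidification gives 2-methoxybenzoic acid F4. Purchased 1,2,3,5-tetramethoxybenzene is acylated with methoxyacetyl chloride and AlCl3 (CH2Cl2, 0 → 23 °C) to 2-methoxy-1-(2,3,4,6-tetramethoxyphenyl)ethan-1-one F5. In the same flask the Lewis acid should cleave the crowded ortho methyl ether that is flanked by a second methoxy group, giving 1-(2-hydroxy-3,4,6-trimethoxyphenyl)-2-methoxyethan-1-one F6. Esterification of F6 with F4 (EDC·HCl, DMAP, CH2Cl2) gives 3,5,6-trimethoxy-2-(methoxyacetyl)phenyl 2-methoxybenzoate F7. Baker–Venkataraman acyl transfer (KOH, pyridine, 50 °C) gives 1-(2-hydroxy-3,4,6-trimethoxyphenyl)-2-methoxy-3-(2-methoxyphenyl)propane-1,3-dione F8. Cyclodehydration (H2SO4 cat., AcOH, 90 °C) gives 3,5,7,8,2'-pentamethoxyflavone F9. BCl3 (CH2Cl2, 0 °C) should then cleave only the methyl ether peri to the C4 carbonyl, through the six-membered boron chelate, to give 18.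

Step 4. Enolization at the benzylic, ketone-flanked C2–H of 6 under the alkaline peroxide conditions may divert the substrate into oxidative degradation or ring opening before hydroperoxide adds to C5. The fallback sets out from 6 and returns at 8, and brings in the C4 oxygen as halogen instead. Bromine addition to the enone (Br2, 1 equiv, CH2Cl2, −78 °C) gives 4,5-dibromo-6-methoxy-2-(2-methoxyphenyl)tetrahydro-2H-pyran-3-one F10. Et3N in the same flask removes HBr to give 4-bromo-6-methoxy-2-(2-methoxyphenyl)-2H-pyran-3(6H)-one F11. Heating F11 in aqueous H3PO4 (90 °C) should exchange bromide for hydroxyl with loss of methanol to give 8, as in the halogen route to maltol. One equivalent of bromine at low temperature in a non-polar solvent is needed to hold back bromination of the anisole ring, which is why this is the second choice.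

Further compounds
F1 | step 9 | 6-(chlorozincio)-3-methoxy-2-(2-methoxyphenyl)-4H-pyran-4-one | COc1ccccc1-c1oc([Zn]Cl)cc(=O)c1OC
F2 | step 9 | 6-iodo-3-methoxy-2-(2-methoxyphenyl)-4H-pyran-4-one | COc1ccccc1-c1oc(I)cc(=O)c1OC
F3 | step 9 | [5-methoxy-6-(2-methoxyphenyl)-4-oxo-4H-pyran-2-yl]magnesium chloride | COc1ccccc1-c1oc([Mg]Cl)cc(=O)c1OC
F4 | step 11 | 2-methoxybenzoic acid | COc1ccccc1C(=O)O
F5 | step 11 | 2-methoxy-1-(2,3,4,6-tetramethoxyphenyl)ethan-1-one | COCC(=O)c1c(OC)cc(OC)c(OC)c1OC
F6 | step 11 | 1-(2-hydroxy-3,4,6-trimethoxyphenyl)-2-methoxyethan-1-one | COCC(=O)c1c(OC)cc(OC)c(OC)c1O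
F7 | step 11 | 3,5,6-trimethoxy-2-(methoxyacetyl)phenyl 2-methoxybenzoate | COCC(=O)c1c(OC)cc(OC)c(OC)c1OC(=O)c1ccccc1OC
F8 | step 11 | 1-(2-hydroxy-3,4,6-trimethoxyphenyl)-2-methoxy-3-(2-methoxyphenyl)propane-1,3-dione | COC(C(=O)c1ccccc1OC)C(=O)c1c(OC)cc(OC)c(OC)c1O
F9 | step 11 | 3,5,7,8,2'-pentamethoxyflavone | COc1ccccc1-c1oc2c(OC)c(OC)cc(OC)c2c(=O)c1OC
F10 | step 4 | 4,5-dibromo-6-methoxy-2-(2-methoxyphenyl)tetrahydro-2H-pyran-3-one | COc1ccccc1C1OC(OC)C(Br)C(Br)C1=O
F11 | step 4 | 4-bromo-6-methoxy-2-(2-methoxyphenyl)-2H-pyran-3(6H)-one | COc1ccccc1C1OC(OC)C=C(Br)C1=O
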